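**Plan**

1. Retrosynthesis: the three O‑benzyl groups and a silyl group on C7' come off last. The benzene ring of the 2,3‑dihydrobenzofuran is then cut at C4'–C5', C6'–C7' and C3a'–C7a' in a (2+2+2) sense (primed numbers: benzofuran; unprimed: butenolide).
2. Enabling feature: that benzene ring carries O1' (on C7a'), the C3' methylene (on C3a') and the benzylic CH2 to the butenolide (on C5') in a 1,2,4‑pattern. This maps onto an ynol‑ether 1,6‑diyne (C3a'/C4' and C7a'/C7') plus the alkyne of a C5‑propargyl butenolide (C5'/C6').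
3. Monoyne: the butenolide ring is made first by aldol–lactonisation of 4‑hydroxyphenylpyruvic acid with methyl glyoxylate; the C5–CH2 bond follows by phase‑transfer propargylation.
4. Diyne: the C3'–C3a' bond comes from acetylide opening of a resolved epoxide, the O1'–C7a' bond from a dichlorovinyl ether; a bulky silyl group caps the ynol ether terminus.
5. Forward ring order: butenolide, then dihydrofuran and benzene rings together in the cycloaddition, then protodesilylation and hydrogenolysis.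
6. Stereochemistry: butenolide C5 (S) is set by the chiral ammonium ion pair in the propargylation; benzofuran C2' (S) comes from hydrolytic kinetic resolution of the epoxide. No bond at either centre is made or broken afterwards.

Key step: step 11

Assumption: the cinchonidinium catalyst written in step 3 is taken to give the 2S product; if a trial shows the opposite sense of induction, the pseudo‑enantiomeric cinchoninium salt is used instead.

**Route**

Step 1
Reactants: 1 4‑hydroxyphenylpyruvic acid; 2 methyl glyoxylate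
Product: 4 methyl 4‑hydroxy‑3‑(4‑hydroxyphenyl)‑5‑oxo‑2,5‑dihydrofuran‑2‑carboxylate, via open‑chain aldol adduct 3 (not isolated)
Conditions: Et3N, THF, 0 °C to rt; then 2 M HCl, rt
Reagents that add atoms: none
Why: Aldol–lactonisation: the enolised C3 of the arylpyruvate adds to the very electrophilic aldehyde of 2 and, on acidification, the γ‑hydroxy α‑keto acid 3 lactonises and enolises to the 3‑hydroxybutenolide, as arylpyruvic acids are known to do with aldehydes; C5 is formed racemic and is set in step 3.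

Step 2
Reactants: 4 methyl 4‑hydroxy‑3‑(4‑hydroxyphenyl)‑5‑oxo‑2,5‑dihydrofuran‑2‑carboxylate
Product: 5 methyl 4‑(benzyloxy)‑3‑[4‑(benzyloxy)phenyl]‑5‑oxo‑2,5‑dihydrofuran‑2‑carboxylate
Conditions: BnOH, PPh3, DIAD, THF, 0 °C to rt
Reagents that add atoms: benzyl alcohol, OCc1ccccc1
Why: Mitsunobu etherification alkylates the two acidic hydroxyls (enol and phenol) under neutral conditions, so the acidic C5–H is not C‑benzylated as it could be with base and benzyl bromide.

Step 3
Reactants: 5 methyl 4‑(benzyloxy)‑3‑[4‑(benzyloxy)phenyl]‑5‑oxo‑2,5‑dihydrofuran‑2‑carboxylate; 6 propargyl bromide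
Product: 7 methyl (2S)‑4‑(benzyloxy)‑3‑[4‑(benzyloxy)phenyl]‑5‑oxo‑2‑(prop‑2‑yn‑1‑yl)‑2,5‑dihydrofuran‑2‑carboxylate
Conditions: O‑allyl‑N‑(9‑anthracenylmethyl)cinchonidinium bromide (10 mol%), Cs2CO3, toluene, −20 °C
Reagents that add atoms: none
Why: Asymmetric phase‑transfer alkylation: Cs2CO3 deprotonates the doubly activated C5–H to a planar 5‑(methoxycarbonyl)‑2‑oxidofuran, which should be alkylated at the ester‑bearing C5 (C3 carries the benzyloxy group and C5 attack restores the conjugated butenolide) inside the chiral ammonium ion pair, whose anthracenylmethyl wall shields one face and so sets the 2S quaternary centre, as in the known phase‑transfer γ‑alkylation of phthalide 3‑carboxylates and α‑alkylation of α‑acyloxy malonates.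

Step 4
Reactants: 8 2‑methylbut‑3‑en‑2‑ol
Product: 9 benzyl 2‑methylbut‑3‑en‑2‑yl ether
Conditions: NaH, BnBr, Bu4NI (cat.), THF, 0 °C to reflux
Reagents that add atoms: benzyl bromide, BrCc1ccccc1
Why: Williamson etherification of the tertiary sodium alkoxide with a reactive benzylic halide gives an ether that cannot migrate to the neighbouring oxygen in the later alkoxide steps (as a silyl group would) and that leaves with the other benzyl groups in step 13.

Step 5
Reactants: 9 benzyl 2‑methylbut‑3‑en‑2‑yl ether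
Product: 10 rac‑2‑[2‑(benzyloxy)propan‑2‑yl]oxirane
Conditions: mCPBA, NaHCO3, CH2Cl2, rt
Reagents that add atoms: 3‑chloroperoxybenzoic acid (mCPBA), O=C(OO)c1cccc(Cl)c1
Why: Prilezhaev epoxidation of the only alkene; the racemate is resolved in step 6.

Step 6
Reactants: 10 rac‑2‑[2‑(benzyloxy)propan‑2‑yl]oxirane
Product: 11 (2S)‑2‑[2‑(benzyloxy)propan‑2‑yl]oxirane
Conditions: (R,R)‑(salen)Co(OAc) [salen = N,N'‑bis(3,5‑di‑tert‑butylsalicylidene)cyclohexane‑1,2‑diaminate] (1 mol%), H2O (0.55 equiv), THF, 0 °C to rt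
Reagents that add atoms: none
Why: Jacobsen hydrolytic kinetic resolution: the trivalent cobalt salen complex should hydrolyse the (R)‑epoxide to its diol much faster than the (S)‑epoxide, which is recovered and carries the future C2' configuration; the (R,R)‑catalyst is expected to leave the S enantiomer by analogy with epichlorohydrin and methyl glycidate, and terminal epoxides with a quaternary α‑carbon such as tert‑butyloxirane are known substrates.

Step 7
Reactants: 11 (2S)‑2‑[2‑(benzyloxy)propan‑2‑yl]oxirane; 12 ethynyltrimethylsilane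
Product: 13 (3S)‑2‑(benzyloxy)‑2‑methyl‑6‑(trimethylsilyl)hex‑5‑yn‑3‑ol
Conditions: 12, n‑BuLi, THF, −78 °C; BF3·OEt2; then 11, −78 °C
Reagents that add atoms: none
Why: Yamaguchi–Hirao alkynylation: the BF3‑activated epoxide is opened by the lithium acetylide in an SN2 reaction at the unhindered CH2, so the C–O bond of the stereocentre is untouched and 3S follows from 11; the TMS cap keeps this alkyne terminus inert in steps 8 and 9.

Step 8
Reactants: 13 (3S)‑2‑(benzyloxy)‑2‑methyl‑6‑(trimethylsilyl)hex‑5‑yn‑3‑ol; 14 trichloroethylene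
Product: 15 {(4S)‑5‑(benzyloxy)‑4‑[(E)‑1,2‑dichloroethenyloxy]‑5‑methylhex‑1‑yn‑1‑yl}trimethylsilane
Conditions: KH, THF, 0 °C to rt; then 14, −50 °C to rt
Reagents that add atoms: none
Why: O‑Dichlorovinylation: the potassium alkoxide adds in an anti fashion to dichloroacetylene formed in situ from trichloroethylene, the established first stage of ynol ether synthesis from hindered secondary alcohols, and the carbinol configuration is untouched.

Step 9
Reactants: 15 {(4S)‑5‑(benzyloxy)‑4‑[(E)‑1,2‑dichloroethenyloxy]‑5‑methylhex‑1‑yn‑1‑yl}trimethylsilane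
Product: 18 tert‑butyl({[(3S)‑2‑(benzyloxy)‑2‑methyl‑6‑(trimethylsilyl)hex‑5‑yn‑3‑yl]oxy}ethynyl)dimethylsilane, via chloroethynyl ether 16 (not isolated), via lithium alkoxyacetylide 17 (not isolated)
Conditions: n‑BuLi (2.3 equiv), THF, −78 to −40 °C; then TBSOTf, −78 to 0 °C
Reagents that add atoms: tert‑butyldimethylsilyl trifluoromethanesulfonate (TBSOTf), CC(C)(C)[Si](C)(C)OS(=O)(=O)C(F)(F)F
Why: Elimination–silylation: dehydrochlorination gives the chloroalkyne 16, chlorine–lithium exchange gives the acetylide 17, and C‑silylation by the silyl triflate caps the ynol ether terminus with a group bulky enough to steer step 11 that, unlike TMS, survives step 10.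

Step 10
Reactants: 18 tert‑butyl({[(3S)‑2‑(benzyloxy)‑2‑methyl‑6‑(trimethylsilyl)hex‑5‑yn‑3‑yl]oxy}ethynyl)dimethylsilane
Product: 19 tert‑butyl({[(3S)‑2‑(benzyloxy)‑2‑methylhex‑5‑yn‑3‑yl]oxy}ethynyl)dimethylsilane
Conditions: K2CO3 (cat.), MeOH–THF, 0 °C to rt
Reagents that add atoms: none
Why: Chemoselective protodesilylation: methoxide cleaves alkynyl–SiMe3 bonds orders of magnitude faster than alkynyl–SiMe2tBu bonds, so only the alkyl alkyne should be unmasked, and the ynol ether itself is stable to base.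

Step 11
Reactants: 19 tert‑butyl({[(3S)‑2‑(benzyloxy)‑2‑methylhex‑5‑yn‑3‑yl]oxy}ethynyl)dimethylsilane; 7 methyl (2S)‑4‑(benzyloxy)‑3‑[4‑(benzyloxy)phenyl]‑5‑oxo‑2‑(prop‑2‑yn‑1‑yl)‑2,5‑dihydrofuran‑2‑carboxylate
Product: 20 methyl (2S)‑4‑(benzyloxy)‑3‑[4‑(benzyloxy)phenyl]‑2‑({(2S)‑2‑[2‑(benzyloxy)propan‑2‑yl]‑7‑[tert‑butyl(dimethyl)silyl]‑2,3‑dihydro‑1‑benzofuran‑5‑yl}methyl)‑5‑oxo‑2,5‑dihydrofuran‑2‑carboxylate
Conditions: Cp*RuCl(cod) (10 mol%), ClCH2CH2Cl, rt to 40 °C, slow addition of 19 to 7 (1.5 equiv)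
Reagents that add atoms: none
Why: Proposed new method: oxidative cyclisation of the two alkynes of 19 on the divalent ruthenium fragment Cp*RuCl should give a bicyclic ruthenacycle, closing the dihydrofuran ring by C3a'–C7a' bond formation between the two internal alkyne carbons; the alkyne of 7 then inserts on the unhindered C4' side and reductive elimination forms C4'–C5' and C6'–C7', closing the benzene ring. The closest known reaction type is the Cp*RuCl(cod)‑catalysed (2+2+2) cycloaddition of unsymmetrical 1,6‑diynes with terminal alkynes, together with the rhodium‑catalysed variant on ynamide‑tethered silyl diynes that gives indolines; the ynol‑ether tether is the extension. The dihydrofuran ring thus closes by intramolecular alkyne–alkyne coupling in the metallacycle and the benzene ring by intermolecular alkyne insertion and reductive elimination. No stereocentre is formed, and C2' of the tether and C5 of the butenolide are spectators with no bond to them made or broken. The step needs meta regiochemistry (benzylic carbon on C5', not C6'), secured by the bulky silyl group on C7' which keeps the substituted alkyne carbon away from that terminus, and cross‑ over homo‑cyclotrimerisation, secured by the fast intramolecular metallacycle formation of the tethered diyne, its capped terminus and slow addition of 19 to excess 7. The temperature is held at or below 40 °C because secondary alkyl ynol ethers fragment to ketenes on heating.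

Step 12
Reactants: 20 methyl (2S)‑4‑(benzyloxy)‑3‑[4‑(benzyloxy)phenyl]‑2‑({(2S)‑2‑[2‑(benzyloxy)propan‑2‑yl]‑7‑[tert‑butyl(dimethyl)silyl]‑2,3‑dihydro‑1‑benzofuran‑5‑yl}methyl)‑5‑oxo‑2,5‑dihydrofuran‑2‑carboxylate
Product: 21 methyl (2S)‑4‑(benzyloxy)‑3‑[4‑(benzyloxy)phenyl]‑2‑({(2S)‑2‑[2‑(benzyloxy)propan‑2‑yl]‑2,3‑dihydro‑1‑benzofuran‑5‑yl}methyl)‑5‑oxo‑2,5‑dihydrofuran‑2‑carboxylate
Conditions: TFA, CH2Cl2, 0 °C to rt
Reagents that add atoms: none
Why: Protodesilylation of an aryl silane: ipso‑protonation at C7', ortho to the ring oxygen, and loss of the silyl group as its trifluoroacetate, a reaction routinely used on silylarenes from alkyne cyclotrimerisation; tert‑butyl on silicon retards this electrophilic cleavage only mildly, and the benzyl ethers, lactone and ester should tolerate short exposure to dilute acid.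

Step 13
Reactants: 21 methyl (2S)‑4‑(benzyloxy)‑3‑[4‑(benzyloxy)phenyl]‑2‑({(2S)‑2‑[2‑(benzyloxy)propan‑2‑yl]‑2,3‑dihydro‑1‑benzofuran‑5‑yl}methyl)‑5‑oxo‑2,5‑dihydrofuran‑2‑carboxylate
Product: 22 methyl (2S)‑4‑hydroxy‑3‑(4‑hydroxyphenyl)‑2‑{[(2S)‑2‑(2‑hydroxypropan‑2‑yl)‑2,3‑dihydro‑1‑benzofuran‑5‑yl]methyl}‑5‑oxo‑2,5‑dihydrofuran‑2‑carboxylate
Conditions: H2 (1 atm), Pd(OH)2/C, EtOAc–MeOH, rt
Reagents that add atoms: none
Why: Hydrogenolysis of the three benzyl ethers (phenol, enol and tertiary alkyl) should give the target, since the tetrasubstituted conjugated butenolide alkene and the non‑benzylic C–O bonds at both stereocentres are inert under these conditions.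

**Compound list**

1 | 4‑hydroxyphenylpyruvic acid | O=C(O)C(=O)Cc1ccc(O)cc1 | starting material
2 | methyl glyoxylate | COC(=O)C=O | starting material
3 | 4‑hydroxy‑3‑(4‑hydroxyphenyl)‑5‑methoxy‑2,5‑dioxopentanoic acid (open‑chain aldol adduct, diastereomer mixture) | COC(=O)C(O)C(c1ccc(O)cc1)C(=O)C(=O)O | intermediate (not isolated)
4 | methyl 4‑hydroxy‑3‑(4‑hydroxyphenyl)‑5‑oxo‑2,5‑dihydrofuran‑2‑carboxylate (racemic) | COC(=O)C1OC(=O)C(O)=C1c1ccc(O)cc1 | intermediate
5 | methyl 4‑(benzyloxy)‑3‑[4‑(benzyloxy)phenyl]‑5‑oxo‑2,5‑dihydrofuran‑2‑carboxylate (racemic) | COC(=O)C1OC(=O)C(OCc2ccccc2)=C1c1ccc(OCc2ccccc2)cc1 | intermediate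
6 | propargyl bromide | C#CCBr | starting material
7 | methyl (2S)‑4‑(benzyloxy)‑3‑[4‑(benzyloxy)phenyl]‑5‑oxo‑2‑(prop‑2‑yn‑1‑yl)‑2,5‑dihydrofuran‑2‑carboxylate | COC(=O)[C@@]1(CC#C)OC(=O)C(OCc2ccccc2)=C1c1ccc(OCc2ccccc2)cc1 | intermediate
8 | 2‑methylbut‑3‑en‑2‑ol | C=CC(C)(C)O | starting material
9 | benzyl 2‑methylbut‑3‑en‑2‑yl ether | C=CC(C)(C)OCc1ccccc1 | intermediate
10 | rac‑2‑[2‑(benzyloxy)propan‑2‑yl]oxirane | CC(C)(OCc1ccccc1)C1CO1 | intermediate
11 | (2S)‑2‑[2‑(benzyloxy)propan‑2‑yl]oxirane | CC(C)(OCc1ccccc1)[C@@H]1CO1 | intermediate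
12 | ethynyltrimethylsilane | C#C[Si](C)(C)C | starting material
13 | (3S)‑2‑(benzyloxy)‑2‑methyl‑6‑(trimethylsilyl)hex‑5‑yn‑3‑ol | C[Si](C)(C)C#CC[C@@H](C(C)(C)OCc1ccccc1)O | intermediate
14 | trichloroethylene | ClC=C(Cl)Cl | starting material
15 | {(4S)‑5‑(benzyloxy)‑4‑[(E)‑1,2‑dichloroethenyloxy]‑5‑methylhex‑1‑yn‑1‑yl}trimethylsilane | C[Si](C)(C)C#CC[C@@H](C(C)(C)OCc1ccccc1)O/C(Cl)=C\Cl | intermediate
16 | {(4S)‑5‑(benzyloxy)‑4‑[(chloroethynyl)oxy]‑5‑methylhex‑1‑yn‑1‑yl}trimethylsilane | C[Si](C)(C)C#CC[C@@H](C(C)(C)OCc1ccccc1)OC#CCl | intermediate (not isolated)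
17 | lithium 2‑{[(3S)‑2‑(benzyloxy)‑2‑methyl‑6‑(trimethylsilyl)hex‑5‑yn‑3‑yl]oxy}ethynide | C[Si](C)(C)C#CC[C@@H](C(C)(C)OCc1ccccc1)OC#C[Li] | intermediate (not isolated)
18 | tert‑butyl({[(3S)‑2‑(benzyloxy)‑2‑methyl‑6‑(trimethylsilyl)hex‑5‑yn‑3‑yl]oxy}ethynyl)dimethylsilane | C[Si](C)(C)C#CC[C@@H](C(C)(C)OCc1ccccc1)OC#C[Si](C)(C)C(C)(C)C | intermediate
19 | tert‑butyl({[(3S)‑2‑(benzyloxy)‑2‑methylhex‑5‑yn‑3‑yl]oxy}ethynyl)dimethylsilane | C#CC[C@@H](C(C)(C)OCc1ccccc1)OC#C[Si](C)(C)C(C)(C)C | intermediate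
20 | methyl (2S)‑4‑(benzyloxy)‑3‑[4‑(benzyloxy)phenyl]‑2‑({(2S)‑2‑[2‑(benzyloxy)propan‑2‑yl]‑7‑[tert‑butyl(dimethyl)silyl]‑2,3‑dihydro‑1‑benzofuran‑5‑yl}methyl)‑5‑oxo‑2,5‑dihydrofuran‑2‑carboxylate | COC(=O)[C@@]1(Cc2cc([Si](C)(C)C(C)(C)C)c3c(c2)C[C@@H](C(C)(C)OCc2ccccc2)O3)OC(=O)C(OCc2ccccc2)=C1c1ccc(OCc2ccccc2)cc1 | intermediate
21 | methyl (2S)‑4‑(benzyloxy)‑3‑[4‑(benzyloxy)phenyl]‑2‑({(2S)‑2‑[2‑(benzyloxy)propan‑2‑yl]‑2,3‑dihydro‑1‑benzofuran‑5‑yl}methyl)‑5‑oxo‑2,5‑dihydrofuran‑2‑carboxylate | COC(=O)[C@@]1(Cc2ccc3c(c2)C[C@@H](C(C)(C)OCc2ccccc2)O3)OC(=O)C(OCc2ccccc2)=C1c1ccc(OCc2ccccc2)cc1 | intermediate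
22 | methyl (2S)‑4‑hydroxy‑3‑(4‑hydroxyphenyl)‑2‑{[(2S)‑2‑(2‑hydroxypropan‑2‑yl)‑2,3‑dihydro‑1‑benzofuran‑5‑yl]methyl}‑5‑oxo‑2,5‑dihydrofuran‑2‑carboxylate | COC(=O)[C@@]1(Cc2ccc3c(c2)C[C@@H](C(C)(C)O)O3)OC(=O)C(O)=C1c1ccc(O)cc1 | target

**Step count**

Total: 13 steps. Longest linear sequence: 10 steps (steps 4 to 13, from 2‑methylbut‑3‑en‑2‑ol 8). The butenolide branch is 3 steps (steps 1 to 3).

**Steps most likely to fail**

Step 11. Oxidative cyclisation of the hindered, electron‑rich silyl ynol ether on ruthenium may be slow. Homo‑oligomerisation of the terminal alkyne, hydration or fragmentation of the ynol ether, or insertion in the wrong orientation could then outrun the cross‑cycloaddition. The fallback uses known chemistry, sets out from epoxide 11 and butenolide 5, and rejoins the route at 21; it closes the dihydrofuran ring by C–O instead of C–C bond formation. Bromine–magnesium exchange on tert‑butyl 3‑bromo‑4‑fluorobenzoate F1 (i‑PrMgCl·LiCl, THF, −20 °C) and CuI‑catalysed opening of 11 at its CH2 should give tert‑butyl 3‑[(2S)‑3‑(benzyloxy)‑2‑hydroxy‑3‑methylbutyl]‑4‑fluorobenzoate F2. KOtBu in THF then closes the ring by intramolecular SNAr at the fluoride para to the ester, with the carbinol C–O bond untouched, to give tert‑butyl (2S)‑2‑[2‑(benzyloxy)propan‑2‑yl]‑2,3‑dihydro‑1‑benzofuran‑5‑carboxylate F3. LiAlH4 reduction gives {(2S)‑2‑[2‑(benzyloxy)propan‑2‑yl]‑2,3‑dihydro‑1‑benzofuran‑5‑yl}methanol F4, and an Appel reaction (CBr4, PPh3) gives (2S)‑2‑[2‑(benzyloxy)propan‑2‑yl]‑5‑(bromomethyl)‑2,3‑dihydro‑1‑benzofuran F5. Asymmetric phase‑transfer benzylation of 5 with F5 under the conditions of step 3 then gives 21 directly.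

Step 3. Facial discrimination in the ammonium–dienolate ion pair may be poor with the small methyl ester, and alkylation may go to C3 or oxygen of the ambident 2‑oxidofuran. The fallback sets out from 5 and rejoins at 7; it answers the selectivity problem by resolution instead of asymmetric catalysis. Alkylation with 6 under achiral phase‑transfer conditions (Bu4NBr, K2CO3, toluene) gives racemic methyl 4‑(benzyloxy)‑3‑[4‑(benzyloxy)phenyl]‑5‑oxo‑2‑(prop‑2‑yn‑1‑yl)‑2,5‑dihydrofuran‑2‑carboxylate F6. Preparative chromatography on a chiral stationary phase separates the enantiomers; the 2S enantiomer is 7.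

Step 8. The alkynyl trimethylsilyl group may transfer to the potassium alkoxide (intermolecular carbon‑to‑oxygen silyl migration), or the hindered alkoxide may add too slowly to dichloroacetylene. The fallback sets out from 13 and rejoins at 18; it avoids any alkoxide. Formylation (formic acetic anhydride, pyridine) gives (3S)‑2‑(benzyloxy)‑2‑methyl‑6‑(trimethylsilyl)hex‑5‑yn‑3‑yl formate F7. Dichloromethylenation of the formate carbonyl with PPh3 and CCl4 (THF, 60 °C) gives {(4S)‑5‑(benzyloxy)‑4‑[(2,2‑dichloroethenyl)oxy]‑5‑methylhex‑1‑yn‑1‑yl}trimethylsilane F8. n‑BuLi then takes F8 through the same chloroalkyne 16 and acetylide 17, and TBSOTf gives 18.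

**Further compounds**

F1 | step 11 | tert‑butyl 3‑bromo‑4‑fluorobenzoate | CC(C)(C)OC(=O)c1ccc(F)c(Br)c1
F2 | step 11 | tert‑butyl 3‑[(2S)‑3‑(benzyloxy)‑2‑hydroxy‑3‑methylbutyl]‑4‑fluorobenzoate | CC(C)(C)OC(=O)c1ccc(F)c(C[C@@H](C(C)(C)OCc2ccccc2)O)c1
F3 | step 11 | tert‑butyl (2S)‑2‑[2‑(benzyloxy)propan‑2‑yl]‑2,3‑dihydro‑1‑benzofuran‑5‑carboxylate | CC(C)(C)OC(=O)c1ccc2c(c1)C[C@@H](C(C)(C)OCc1ccccc1)O2
F4 | step 11 | {(2S)‑2‑[2‑(benzyloxy)propan‑2‑yl]‑2,3‑dihydro‑1‑benzofuran‑5‑yl}methanol | OCc1ccc2c(c1)C[C@@H](C(C)(C)OCc1ccccc1)O2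
F5 | step 11 | (2S)‑2‑[2‑(benzyloxy)propan‑2‑yl]‑5‑(bromomethyl)‑2,3‑dihydro‑1‑benzofuran | BrCc1ccc2c(c1)C[C@@H](C(C)(C)OCc1ccccc1)O2
F6 | step 3 | racemic methyl 4‑(benzyloxy)‑3‑[4‑(benzyloxy)phenyl]‑5‑oxo‑2‑(prop‑2‑yn‑1‑yl)‑2,5‑dihydrofuran‑2‑carboxylate | COC(=O)C1(CC#C)OC(=O)C(OCc2ccccc2)=C1c1ccc(OCc2ccccc2)cc1
F7 | step 8 | (3S)‑2‑(benzyloxy)‑2‑methyl‑6‑(trimethylsilyl)hex‑5‑yn‑3‑yl formate | C[Si](C)(C)C#CC[C@@H](C(C)(C)OCc1ccccc1)OC=O
F8 | step 8 | {(4S)‑5‑(benzyloxy)‑4‑[(2,2‑dichloroethenyl)oxy]‑5‑methylhex‑1‑yn‑1‑yl}trimethylsilane | C[Si](C)(C)C#CC[C@@H](C(C)(C)OCc1ccccc1)OC=C(Cl)Cl
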